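The numbers in the tables were generated by integration with constants of no real substance; the scatter is artificial.

- A ratio of two rates carries this problem: where target and side product both grow in proportion to substrate and free catalyst stays steady, dividing one rate by the other removes time and substrate concentration, so the share depends on that ratio.

the same everywhere: substrate 0.23 M

| flask | free catalyst | temperature | remark | time |
|---|---|---|---|---|
| Wednesday's | 0.74 mM | 54 °C | run made earlier |  |
| Monday's | 1.7 mM | 62 °C | run made earlier |  |
| south-west | 1.1 mM | 50 °C |  | 8.0 min |
| north-east | 1.1 mM | 65 °C |  | 8.0 min |
| east | 1.1 mM |  | at 65 °C until 1.5 min, from then on at 50 °C | 8.0 min |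

- Wednesday's (time / min: target / %, side product / %): 0.667: 5, 9; 1.33: 5, 16; 2.00: 14, 19; 3.00: 16, 27; 4.00: 23, 30; 5.00: 25, 33
- Monday's (time / min: target / %, side product / %): 0.333: 10, 6; 0.667: 17, 13; 1.00: 22, 18; 1.50: 31, 22; 2.00: 36, 27; 3.00: 40, 33

(standard deviation of a reading: 2 percentage points)

- which flask leads in share of target in all that became target or side product or uncatalysed product ("all alike" within 1.5 percentage points) (south-west / north-east / east / all alike)
- share of target in all that became target or side product or uncatalysed product, south-west
- share of target in all that became target or side product or uncatalysed product, north-east
- share of target in all that became target or side product or uncatalysed product, east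

- the share counts what is present at the end, not what went on to other products

- Take the main step by itself: substrate meets free catalyst and gives target, and the share is 100%.
- Now add the side step, which we assume to be first order in substrate and free of catalyst. With free catalyst c taken as steady, target rate over side rate is S = σc, and the share falls to S/(1+S).
- Summing the six readings of each kind in Monday's run gives σ = 0.771 mM⁻¹, the selectivity factor per unit of free catalyst.
- Wednesday's cooler run reads higher, at 0.887 mM⁻¹. Both are readings and carry their scatter.
- We give south-west Wednesday's value and north-east Monday's, the nearer run in temperature. So S is 0.976 in south-west and 0.848 in north-east, and the shares are 49.4% and 45.9%.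
- Last comes uncatalysed product, which no reading shows. With w as its amount per unit of side product, the share is S/(1+S+w), so both figures come down by an amount we cannot read. With equal w the order stands, so we commit to south-west, and we place east, hot first and then cold, between the two.
- The forecast also names south-west, with 51%, 44% and 47% for south-west, north-east and east, figures that are not ours. Its ground: “Monday's better selectivity comes from its catalyst, not its heat”.
- The flasks give south-west as leader, with 43.7%, 32.6% and 35.7% for south-west, north-east and east. At 8.00 min, north-east holds 22.0% uncatalysed product beside 45.0% side product, so w = 0.488 there. Putting this w and our σ into S/(1+S+w) gives 36.3% for north-east, against the 32.6% found.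

    substrate + free catalyst → free catalyst + target (k = 94.6 L mol⁻¹ min⁻¹, Ea = 57.0 kJ mol⁻¹)
    substrate → side product (k = 0.0866 min⁻¹, Ea = 84.0 kJ mol⁻¹)
    free catalyst + target → spent catalyst (k = 0.423 L mol⁻¹ min⁻¹, Ea = 65.0 kJ mol⁻¹)
    substrate → uncatalysed product (k = 0.0416 min⁻¹, Ea = 85.0 kJ mol⁻¹)
    (constants at 50 °C)

- A neighbouring flask is north-east with 2.8 × 10⁻⁴ M free catalyst, all else held. Our σ gives S = 0.216, and the same w gives a share of 12.7%. The computed result is 11.3%.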